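**Plan**

- The last cut is the benzyl ether on the C5' oxygen. Before it, ring B is cut at C5'–C6', C1'–C2' and C2'–C3' into a 2-ethynylchromone, a benzyloxy(1-methoxyvinyl)carbene complex of zerovalent chromium and one CO ligand.
- This cut is open because ring B is a hydroquinone with its oxygens para at C2' and C5', C1' sits next to the C2' hydroxyl, and the C4' methoxy group sits on the carbon between C3'–H and C5'. That is the pattern a carbene benzannulation writes: phenol from CO, alkoxy from the carbene carbon, alkyne substituent beside the phenol.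
- The ethynyl group goes back to a C2 ester (reduction, oxidation, one-carbon homologation). Ring C is cut at O1–C2 and C2–C3 to 2-hydroxy-3,4,5,6-tetramethoxyacetophenone and diethyl oxalate.
- Forward: ring A is bought as 3,4,5-trimethoxyphenol and completed in steps 1–3, ring C closes in step 4, ring B closes in step 11, and hydrogenolysis ends the route.
- The carbene complex comes in two steps from methyl vinyl ether, Cr(CO)6 and benzyl alcohol and enters at step 11.
- The target has no stereocentre and no double-bond geometry to set, so no stereocontrol is needed.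

Key step: step 11

Remark: the numbered starting materials and all reagents on the Conditions lines are assumed to be purchased. The chromium tricarbonyl complex of the key step, bound η6 to ring B, is listed in SMILES as the arene and the Cr(CO)3 fragment separated by a dot, and the acylchromates are drawn in their oxycarbene form.

**Route**

Step 1
Reactants: 1 3,4,5-trimethoxyphenol
Product: 2 1-(6-hydroxy-2,3,4-trimethoxyphenyl)ethanone (2'-hydroxy-4',5',6'-trimethoxyacetophenone)
Conditions: AcOH, BF3·OEt2, 90 °C; then H2O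
Reagents that add atoms: acetic acid, CC(=O)O
Why: Friedel–Crafts C-acylation of a very electron-rich phenol under BF3 activation should go ortho to the hydroxyl, the two open positions being equivalent by symmetry, and chelation of the new ketone to boron deactivates the ring against a second acylation.

Step 2
Reactants: 2 1-(6-hydroxy-2,3,4-trimethoxyphenyl)ethanone
Product: 3 1-(3-bromo-2-hydroxy-4,5,6-trimethoxyphenyl)ethanone
Conditions: NBS (1.05 equiv), MeCN, 0 °C → rt
Reagents that add atoms: N-bromosuccinimide, O=C1CCC(=O)N1Br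
Why: Electrophilic aromatic bromination by NBS should take the only free ring position, which is ortho to the phenol and flanked by a methoxy group, far faster than the ketone α-position.

Step 3
Reactants: 3 1-(3-bromo-2-hydroxy-4,5,6-trimethoxyphenyl)ethanone
Product: 4 1-(2-hydroxy-3,4,5,6-tetramethoxyphenyl)ethanone
Conditions: NaOMe (5 equiv), CuBr (0.2 equiv), MeOH/DMF, 110 °C; then aq. HCl
Reagents that add atoms: sodium methoxide, [Na+].[O-]C
Why: Ullmann-type methoxylation, in which CuBr mediates displacement of the aryl bromide by methoxide, is well precedented for o-bromophenols bearing an acyl group, and the ketone, held as enolate and phenoxide, returns unchanged on acidification.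

Step 4
Reactants: 4 1-(2-hydroxy-3,4,5,6-tetramethoxyphenyl)ethanone; 5 diethyl oxalate
Product: 7 ethyl 5,6,7,8-tetramethoxy-4-oxo-4H-chromene-2-carboxylate, via diketo ester 6 (not isolated)
Conditions: NaOEt (3 equiv), EtOH, reflux; then conc. HCl, EtOH, reflux
Reagents that add atoms: none
Why: Crossed Claisen condensation of the ketone enolate with the non-enolizable oxalate gives the 2,4-diketo ester, and acid then drives attack of the phenol oxygen on the C2 ketone and loss of water (6-exo-trig hemiketal formation, then dehydration) to the chromone-2-carboxylate, the classical route to this ring system.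

Step 5
Reactants: 7 ethyl 5,6,7,8-tetramethoxy-4-oxo-4H-chromene-2-carboxylate
Product: 8 ethyl 5-hydroxy-6,7,8-trimethoxy-4-oxo-4H-chromene-2-carboxylate
Conditions: BCl3 (1.5 equiv), CH2Cl2, −78 → 0 °C; then H2O
Reagents that add atoms: none
Why: Chelation-controlled Lewis acid demethylation: BCl3 bound to the C4 carbonyl can reach only the peri C5 methoxy group through a six-membered chelate, so this ether alone should be cleaved at low temperature while the other three methyl ethers and the ethyl ester are left.

Step 6
Reactants: 8 ethyl 5-hydroxy-6,7,8-trimethoxy-4-oxo-4H-chromene-2-carboxylate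
Product: 9 5-hydroxy-2-(hydroxymethyl)-6,7,8-trimethoxy-4H-chromen-4-one
Conditions: NaBH4 (3 equiv), MeOH/THF, 0 °C → rt; then aq. NH4Cl
Reagents that add atoms: none
Why: Borohydride reduction of an ester is feasible here because the C2 ester is activated by the ring oxygen and the conjugated carbonyl (a vinylogous oxalate), whereas the C4 carbonyl is a vinylogous ester further deactivated as the C5 phenoxide chelate.

Step 7
Reactants: 9 5-hydroxy-2-(hydroxymethyl)-6,7,8-trimethoxy-4H-chromen-4-one
Product: 10 5-hydroxy-6,7,8-trimethoxy-4-oxo-4H-chromene-2-carbaldehyde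
Conditions: activated MnO2 (15 equiv), CH2Cl2, rt
Reagents that add atoms: none
Why: MnO2 oxidation of an allylic-type primary alcohol (the CH2OH sits on the C2=C3 double bond) should stop at the aldehyde and leave the chelated phenol and the methyl ethers alone.

Step 8
Reactants: 10 5-hydroxy-6,7,8-trimethoxy-4-oxo-4H-chromene-2-carbaldehyde
Product: 11 2-ethynyl-5-hydroxy-6,7,8-trimethoxy-4H-chromen-4-one
Conditions: dimethyl (1-diazo-2-oxopropyl)phosphonate (1.5 equiv), K2CO3 (3 equiv), MeOH, 0 °C → rt
Reagents that add atoms: dimethyl (1-diazo-2-oxopropyl)phosphonate, COP(=O)(OC)C(=[N+]=[N-])C(C)=O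
Why: Ohira–Bestmann form of the Seyferth–Gilbert homologation: methanolysis of the reagent gives the dimethyl (diazomethyl)phosphonate anion, Horner–Wadsworth–Emmons addition to the aldehyde and loss of N2 give an alkylidene carbene whose 1,2-hydride shift gives the terminal alkyne, while the C5 phenoxide formed under the conditions lowers the electrophilicity of the pyranone toward methoxide.

Step 9
Reactants: 12 methyl vinyl ether; 13 chromium hexacarbonyl, Cr(CO)6
Product: 16 tetramethylammonium pentacarbonyl(2-methoxyprop-2-enoyl)chromate, via 1-methoxyvinyllithium 14 (not isolated), via lithium acylchromate 15 (not isolated)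
Conditions: t-BuLi, THF, −78 → 0 °C; Cr(CO)6, Et2O/THF, 0 °C → rt; then Me4NBr, H2O
Reagents that add atoms: tetramethylammonium bromide, C[N+](C)(C)C.[Br-]
Why: Deprotonation of the enol ether at its α-carbon gives 1-methoxyvinyllithium, which adds to a CO ligand of Cr(CO)6 in the first stage of the Fischer carbene synthesis, and cation exchange gives a storable acylchromate salt.

Step 10
Reactants: 16 tetramethylammonium pentacarbonyl(2-methoxyprop-2-enoyl)chromate
Product: 18 pentacarbonyl[benzyloxy(1-methoxyvinyl)carbene]chromium, via acetoxycarbene complex 17 (not isolated)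
Conditions: AcBr (1.05 equiv), CH2Cl2, −40 °C; then BnOH (1.2 equiv), −40 → 0 °C
Reagents that add atoms: benzyl alcohol, OCc1ccccc1
Why: O-Acylation of the acylchromate gives an acyloxycarbene complex whose carbene carbon is electrophilic enough for addition–elimination by benzyl alcohol at low temperature, the standard acylation–alcoholysis variant of the Fischer synthesis for alkoxy groups that trialkyloxonium salts cannot deliver.

Step 11
Reactants: 11 2-ethynyl-5-hydroxy-6,7,8-trimethoxy-4H-chromen-4-one; 18 pentacarbonyl[benzyloxy(1-methoxyvinyl)carbene]chromium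
Product: 20 2-[5-(benzyloxy)-2-hydroxy-4-methoxyphenyl]-5-hydroxy-6,7,8-trimethoxy-4H-chromen-4-one, via arene tricarbonylchromium complex 19 (not isolated)
Conditions: 18 (1.5 equiv), THF (0.05 M), 50 °C, Ar; then air, daylight, EtOAc, rt
Reagents that add atoms: none
Why: Thermal loss of one cis CO ligand from 18 opens a site for the alkyne, which inserts into the Cr=C bond so that its unsubstituted carbon (future C6') bonds to the former carbene carbon (C5'), and CO insertion then gives a chromium-bound dienylketene whose ketene carbon (C2') has the chromonyl-bearing carbon (C1') as neighbour. Ring B closes by 6π electrocyclization of this dienylketene, the ketene carbon bonding to the terminal CH2 of the 1-methoxyvinyl group (C3'), and tautomerization of the cyclohexadienone gives the C2' phenol as its Cr(CO)3 complex 19, which air and light strip to 20. The closest known reaction type is the Dötz benzannulation of alkenyl(alkoxy)carbene complexes of zerovalent chromium with terminal alkynes, which is known for acyl-substituted alkynes and for cyclic 1-alkoxyvinyl complexes. No stereocentre is formed. The step needs one sense of alkyne insertion, and the terminal alkyne secures it because the larger chromonyl-bearing carbon is placed away from the alkoxy-substituted carbene carbon and next to the CO-derived carbon. It also needs phenol formation to win over cyclobutenone or furan formation, which an alkenyl carbene in THF near 50 °C favours, and the benzyloxy group on C5' means that no oxidant is needed later to free that oxygen.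

Step 12
Reactants: 20 2-[5-(benzyloxy)-2-hydroxy-4-methoxyphenyl]-5-hydroxy-6,7,8-trimethoxy-4H-chromen-4-one
Product: 21 2-(2,5-dihydroxy-4-methoxyphenyl)-5-hydroxy-6,7,8-trimethoxy-4H-chromen-4-one
Conditions: H2 (1 atm), 10% Pd/C, EtOAc/MeOH, rt; filtration under Ar
Reagents that add atoms: none
Why: Heterogeneous hydrogenolysis of a benzyl aryl ether over palladium is routine on flavones, whose conjugated C2=C3 bond and methyl ethers are not touched at 1 atm and room temperature.

**Compound list**

1 | 3,4,5-trimethoxyphenol | COc1cc(O)cc(OC)c1OC | starting material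
2 | 1-(6-hydroxy-2,3,4-trimethoxyphenyl)ethanone | CC(=O)c1c(O)cc(OC)c(OC)c1OC | intermediate
3 | 1-(3-bromo-2-hydroxy-4,5,6-trimethoxyphenyl)ethanone | CC(=O)c1c(O)c(Br)c(OC)c(OC)c1OC | intermediate
4 | 1-(2-hydroxy-3,4,5,6-tetramethoxyphenyl)ethanone | CC(=O)c1c(O)c(OC)c(OC)c(OC)c1OC | intermediate
5 | diethyl oxalate | CCOC(=O)C(=O)OCC | starting material
6 | ethyl 4-(2-hydroxy-3,4,5,6-tetramethoxyphenyl)-2,4-dioxobutanoate | CCOC(=O)C(=O)CC(=O)c1c(O)c(OC)c(OC)c(OC)c1OC | intermediate
7 | ethyl 5,6,7,8-tetramethoxy-4-oxo-4H-chromene-2-carboxylate | CCOC(=O)c1cc(=O)c2c(OC)c(OC)c(OC)c(OC)c2o1 | intermediate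
8 | ethyl 5-hydroxy-6,7,8-trimethoxy-4-oxo-4H-chromene-2-carboxylate | CCOC(=O)c1cc(=O)c2c(O)c(OC)c(OC)c(OC)c2o1 | intermediate
9 | 5-hydroxy-2-(hydroxymethyl)-6,7,8-trimethoxy-4H-chromen-4-one | OCc1cc(=O)c2c(O)c(OC)c(OC)c(OC)c2o1 | intermediate
10 | 5-hydroxy-6,7,8-trimethoxy-4-oxo-4H-chromene-2-carbaldehyde | O=Cc1cc(=O)c2c(O)c(OC)c(OC)c(OC)c2o1 | intermediate
11 | 2-ethynyl-5-hydroxy-6,7,8-trimethoxy-4H-chromen-4-one | C#Cc1cc(=O)c2c(O)c(OC)c(OC)c(OC)c2o1 | intermediate
12 | methyl vinyl ether | COC=C | starting material
13 | chromium hexacarbonyl, Cr(CO)6 | O=C=[Cr](=C=O)(=C=O)(=C=O)(=C=O)=C=O | starting material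
14 | 1-methoxyvinyllithium | [Li]C(=C)OC | intermediate
15 | lithium pentacarbonyl(2-methoxyprop-2-enoyl)chromate, Li[(CO)5CrC(O)C(OMe)=CH2] | [Li+].[O-]C(C(=C)OC)=[Cr](=C=O)(=C=O)(=C=O)(=C=O)=C=O | intermediate
16 | tetramethylammonium pentacarbonyl(2-methoxyprop-2-enoyl)chromate, Me4N[(CO)5CrC(O)C(OMe)=CH2] | C[N+](C)(C)C.[O-]C(C(=C)OC)=[Cr](=C=O)(=C=O)(=C=O)(=C=O)=C=O | intermediate
17 | pentacarbonyl[acetoxy(1-methoxyvinyl)carbene]chromium | CC(=O)OC(C(=C)OC)=[Cr](=C=O)(=C=O)(=C=O)(=C=O)=C=O | intermediate
18 | pentacarbonyl[benzyloxy(1-methoxyvinyl)carbene]chromium | COC(=C)C(OCc1ccccc1)=[Cr](=C=O)(=C=O)(=C=O)(=C=O)=C=O | intermediate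
19 | tricarbonyl{η6-2-[5-(benzyloxy)-2-hydroxy-4-methoxyphenyl]-5-hydroxy-6,7,8-trimethoxy-4H-chromen-4-one}chromium, Cr(CO)3 on ring B | COc1cc(O)c(-c2cc(=O)c3c(O)c(OC)c(OC)c(OC)c3o2)cc1OCc1ccccc1.O=C=[Cr](=C=O)=C=O | intermediate
20 | 2-[5-(benzyloxy)-2-hydroxy-4-methoxyphenyl]-5-hydroxy-6,7,8-trimethoxy-4H-chromen-4-one | COc1cc(O)c(-c2cc(=O)c3c(O)c(OC)c(OC)c(OC)c3o2)cc1OCc1ccccc1 | intermediate
21 | 2-(2,5-dihydroxy-4-methoxyphenyl)-5-hydroxy-6,7,8-trimethoxy-4H-chromen-4-one | COc1cc(O)c(-c2cc(=O)c3c(O)c(OC)c(OC)c(OC)c3o2)cc1O | target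

**Count**

Total steps: 12. Longest linear sequence: 10 (steps 1–8, 11 and 12); the carbene branch (steps 9 and 10) joins at step 11.

**Steps most likely to fail**

1. Step 11 (benzannulation). The chromonyl group makes the alkyne electron-poor, so insertion into the chromium carbene may be slow. Alkyne oligomerization, cyclobutenone or furan formation, or erosion of the insertion sense could then compete with phenol formation. The fallback is a classical flavone construction that sets out from acetophenone 4 and comes back to the route at target 21. Purchased methoxyhydroquinone (2-methoxybenzene-1,4-diol) is benzylated twice (BnBr, K2CO3, DMF) to 1,4-bis(benzyloxy)-2-methoxybenzene F1. Vilsmeier–Haack formylation (POCl3, DMF) at the position para to the methoxy group gives 2,5-bis(benzyloxy)-4-methoxybenzaldehyde F2. Claisen–Schmidt condensation of this aldehyde with 4 (KOH, EtOH, rt) gives (E)-3-[2,5-bis(benzyloxy)-4-methoxyphenyl]-1-(2-hydroxy-3,4,5,6-tetramethoxyphenyl)prop-2-en-1-one F3. Catalytic I2 in DMSO at 120 °C closes ring C by oxa-Michael addition and dehydrogenation to 2-[2,5-bis(benzyloxy)-4-methoxyphenyl]-5,6,7,8-tetramethoxy-4H-chromen-4-one F4. BCl3 (CH2Cl2, −78 → 0 °C) should then cleave both benzyl ethers and the chelated C5 methyl ether to give 21.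

2. Step 8 (alkyne from the aldehyde). Methoxide may add to C2 of the pyranone and open ring C, or the very electrophilic aldehyde may rest as its hemiacetal so that the olefination stalls. The fallback forms the C2–alkyne bond by cross-coupling; it sets out from acetophenone 4 and comes back at alkyne 11. Condensation of 4 with N,N-dimethylformamide dimethyl acetal (toluene, 90 °C) gives (E)-3-(dimethylamino)-1-(2-hydroxy-3,4,5,6-tetramethoxyphenyl)prop-2-en-1-one F5. Aqueous HCl in CH2Cl2 cyclizes it to 5,6,7,8-tetramethoxy-4H-chromen-4-one F6. C2-selective zincation with a TMP-zinc amide in the presence of MgCl2 (TMP2Zn·2MgCl2·2LiCl, THF, −30 °C) and quenching with I2 gives 2-iodo-5,6,7,8-tetramethoxy-4H-chromen-4-one F7. BCl3 (CH2Cl2, −78 → 0 °C) frees the C5 hydroxyl to give 5-hydroxy-2-iodo-6,7,8-trimethoxy-4H-chromen-4-one F8. Sonogashira coupling with trimethylsilylacetylene (PdCl2(PPh3)2, CuI, Et3N, THF, rt) gives 5-hydroxy-6,7,8-trimethoxy-2-[(trimethylsilyl)ethynyl]-4H-chromen-4-one F9. Bu4NF buffered with AcOH (THF, 0 °C) removes the silyl group to give 11.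

3. Step 10 (benzyloxy group onto the carbene carbon). The acyloxycarbene may decompose before alcoholysis, or benzyl alcohol may add across the enol ether double bond under the acid set free. The fallback unveils the C5' oxygen oxidatively instead of through a protecting group; it sets out from salt 16 and comes back at target 21. O-Methylation of 16 with Me3OBF4 (CH2Cl2, 0 °C), the standard Fischer alkylation, gives pentacarbonyl[methoxy(1-methoxyvinyl)carbene]chromium F10. Benzannulation with 11 under the conditions of step 11 gives 5-hydroxy-2-(2-hydroxy-4,5-dimethoxyphenyl)-6,7,8-trimethoxy-4H-chromen-4-one F11. The C5' and C4' methyl ethers cannot be told apart by dealkylation, so the p-methoxyphenol of ring B is oxidized with (NH4)2Ce(NO3)6 (2 equiv, aq. MeCN, 0 °C) to 2-(5-hydroxy-6,7,8-trimethoxy-4-oxo-4H-chromen-2-yl)-5-methoxycyclohexa-2,5-diene-1,4-dione F12. The oxidant is limited to two equivalents so that the chelated, acyl-deactivated C5 phenol of ring A is attacked more slowly, with PhI(OAc)2 in aqueous MeCN as a milder choice. Reduction with aqueous Na2S2O4 in EtOAc then gives hydroquinone 21.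

**Further compounds**

F1 | step 11 | 1,4-bis(benzyloxy)-2-methoxybenzene | COc1cc(OCc2ccccc2)ccc1OCc1ccccc1
F2 | step 11 | 2,5-bis(benzyloxy)-4-methoxybenzaldehyde | COc1cc(OCc2ccccc2)c(C=O)cc1OCc1ccccc1
F3 | step 11 | (E)-3-[2,5-bis(benzyloxy)-4-methoxyphenyl]-1-(2-hydroxy-3,4,5,6-tetramethoxyphenyl)prop-2-en-1-one | COc1cc(OCc2ccccc2)c(/C=C/C(=O)c2c(O)c(OC)c(OC)c(OC)c2OC)cc1OCc1ccccc1
F4 | step 11 | 2-[2,5-bis(benzyloxy)-4-methoxyphenyl]-5,6,7,8-tetramethoxy-4H-chromen-4-one | COc1cc(OCc2ccccc2)c(-c2cc(=O)c3c(OC)c(OC)c(OC)c(OC)c3o2)cc1OCc1ccccc1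
F5 | step 8 | (E)-3-(dimethylamino)-1-(2-hydroxy-3,4,5,6-tetramethoxyphenyl)prop-2-en-1-one | CN(C)/C=C/C(=O)c1c(O)c(OC)c(OC)c(OC)c1OC
F6 | step 8 | 5,6,7,8-tetramethoxy-4H-chromen-4-one | O=c1ccoc2c(OC)c(OC)c(OC)c(OC)c12
F7 | step 8 | 2-iodo-5,6,7,8-tetramethoxy-4H-chromen-4-one | O=c1cc(I)oc2c(OC)c(OC)c(OC)c(OC)c12
F8 | step 8 | 5-hydroxy-2-iodo-6,7,8-trimethoxy-4H-chromen-4-one | O=c1cc(I)oc2c(OC)c(OC)c(OC)c(O)c12
F9 | step 8 | 5-hydroxy-6,7,8-trimethoxy-2-[(trimethylsilyl)ethynyl]-4H-chromen-4-one | C[Si](C)(C)C#Cc1cc(=O)c2c(O)c(OC)c(OC)c(OC)c2o1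
F10 | step 10 | pentacarbonyl[methoxy(1-methoxyvinyl)carbene]chromium | COC(=C)C(OC)=[Cr](=C=O)(=C=O)(=C=O)(=C=O)=C=O
F11 | step 10 | 5-hydroxy-2-(2-hydroxy-4,5-dimethoxyphenyl)-6,7,8-trimethoxy-4H-chromen-4-one | COc1cc(O)c(-c2cc(=O)c3c(O)c(OC)c(OC)c(OC)c3o2)cc1OC
F12 | step 10 | 2-(5-hydroxy-6,7,8-trimethoxy-4-oxo-4H-chromen-2-yl)-5-methoxycyclohexa-2,5-diene-1,4-dione | COC1=CC(=O)C(=CC1=O)c1cc(=O)c2c(O)c(OC)c(OC)c(OC)c2o1
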